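**Retrosynthetic overview**
1. The route rests on the (Z)-2-methylbut-2-enoyl (angeloyl) ester on the phenolic oxygen at C1 of the benzene ring, ortho to the carbon bearing the 2,2-disubstituted oxirane. Its C2=C3 bond slips to the E geometry of the tiglate on the side-chain CH2–O once the acid is activated, so the acyl group is built in place from (Z)-2-bromobut-2-ene, CO and the free phenol (acyl C–alkenyl C and acyl C–O bonds) by palladium catalysis.
2. The carbonylation is run while the ortho side chain is still a 2-arylallyl silyl ether. A free phenol next to the benzylic oxirane would open it under amine base, and aryl oxiranes can isomerise under phosphine-ligated zerovalent palladium, so the oxirane is made afterwards.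
3. After the key step: desilylation, titanium–tartrate epoxidation of the 2-arylallyl alcohol (sets the quaternary oxirane carbon), then tigloylation of the primary alcohol. The oxirane is the only ring formed; the benzene ring is bought.
4. Before it: the aryl–C(=CH2) bond comes from Suzuki coupling of 2-bromo-4-methoxy-5-methylphenol with an α-borylated allyl silyl ether.

Key step: step 4

Assumption: (Z)-2-bromobut-2-ene is used as the geometrically pure isomer with the two methyl groups trans (Br cis to the C3 methyl); carbonylation with retention turns this isomer into the angelate, not the tiglate.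

**Step 1**
Reactants: 1 4-methoxy-3-methylphenol
Product: 2 2-bromo-4-methoxy-5-methylphenol
Conditions: NBS (1.0 equiv), i-Pr2NH (10 mol%), CH2Cl2, 0 °C
Reagents that add atoms: N-bromosuccinimide, O=C1CCC(=O)N1Br
Why: Electrophilic aromatic bromination (amine-catalysed ortho-bromination of a phenol): with the para position blocked by OMe, bromine should enter ortho to OH at C6, which is para to the methyl group and the less hindered of the two ortho sites.

**Step 2**
Reactants: 3 tert-butyldimethyl(prop-2-yn-1-yloxy)silane
Product: 4 tert-butyldimethyl{[2-(4,4,5,5-tetramethyl-1,3,2-dioxaborolan-2-yl)prop-2-en-1-yl]oxy}silane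
Conditions: B2pin2, MeOH, CuCl (5 mol%), 1,3-bis(2,4,6-trimethylphenyl)imidazolinium chloride (5 mol%), NaOt-Bu (20 mol%), THF, −50 °C to rt
Reagents that add atoms: bis(pinacolato)diboron, CC1(C)OB(OC1(C)C)B1OC(C)(C)C(C)(C)O1
Why: Copper-catalysed protoboration of a terminal alkyne: the N-aryl carbene–copper boryl species adds syn with boron at the internal carbon next to the CH2OSi group, and MeOH protonates the alkenylcopper.

**Step 3**
Reactants: 2 2-bromo-4-methoxy-5-methylphenol; 4 tert-butyldimethyl{[2-(4,4,5,5-tetramethyl-1,3,2-dioxaborolan-2-yl)prop-2-en-1-yl]oxy}silane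
Product: 5 2-[3-(tert-butyldimethylsilyloxy)prop-1-en-2-yl]-4-methoxy-5-methylphenol
Conditions: Pd(OAc)2 (3 mol%), SPhos (6 mol%), K3PO4, 1,4-dioxane/H2O, 80 °C
Reagents that add atoms: none
Why: Suzuki–Miyaura coupling: the electron-rich biarylphosphine allows oxidative addition into the C–Br bond of the bromophenoxide, and the 1,1-disubstituted alkenylboronate transfers while the free phenol and the silyl ether are tolerated.

**Step 4**
Reactants: 5 2-[3-(tert-butyldimethylsilyloxy)prop-1-en-2-yl]-4-methoxy-5-methylphenol; 6 (Z)-2-bromobut-2-ene; 7 carbon monoxide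
Product: 8 2-[3-(tert-butyldimethylsilyloxy)prop-1-en-2-yl]-4-methoxy-5-methylphenyl (Z)-2-methylbut-2-enoate
Conditions: Pd(OAc)2 (5 mol%), Xantphos (6 mol%), Et3N (2.5 equiv), CO (1 atm), toluene, 70 °C, closed vessel
Reagents that add atoms: none
Why: Pd(OAc)2 is reduced in the flask to zerovalent palladium, which inserts into the C(sp2)–Br bond of 6 with retention of the alkene geometry; CO then inserts to give the (Z)-2-methylbut-2-enoyl palladium bromide of divalent palladium, the triethylammonium phenoxide of 5 displaces bromide, and C–O reductive elimination releases the aryl ester and returns zerovalent palladium. This is the Heck-type alkoxy/aryloxycarbonylation of alkenyl halides, here with a phenol as the oxygen nucleophile. No ring is closed and no stereocentre is formed; what the step must deliver is the Z geometry, which should carry over from 6 because neither oxidative addition nor migratory insertion touches the double bond and no acid chloride, carbodiimide or nucleophilic amine catalyst is present to open a conjugate-addition or vinylketene path to the E isomer. Chemoselectivity rests on the substrate: the allylic oxygen of 5 is a silyl ether that zerovalent palladium does not ionise, the phenol is the only free OH, and CO insertion under the wide-bite-angle Xantphos ligand should outrun Heck addition to the 1,1-disubstituted alkene. The ortho-substituted phenol should still react because the acylpalladium species is a strong acylating agent.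

**Step 5**
Reactants: 8 2-[3-(tert-butyldimethylsilyloxy)prop-1-en-2-yl]-4-methoxy-5-methylphenyl (Z)-2-methylbut-2-enoate
Product: 9 2-(3-hydroxyprop-1-en-2-yl)-4-methoxy-5-methylphenyl (Z)-2-methylbut-2-enoate
Conditions: HF·pyridine, pyridine, THF, 0 °C to rt
Reagents that add atoms: none
Why: Fluoride-mediated cleavage of the primary silyl ether under buffered, weakly acidic conditions, in which no alkoxide forms that could attack the neighbouring aryl ester or isomerise the angelate.

**Step 6**
Reactants: 9 2-(3-hydroxyprop-1-en-2-yl)-4-methoxy-5-methylphenyl (Z)-2-methylbut-2-enoate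
Product: 10 2-[(2S)-2-(hydroxymethyl)oxiran-2-yl]-4-methoxy-5-methylphenyl (Z)-2-methylbut-2-enoate
Conditions: Ti(Oi-Pr)4 (20 mol%), L-(+)-diisopropyl (2R,3R)-tartrate (24 mol%), t-BuOOH (decane), 4 Å MS, CH2Cl2, −20 °C; non-basic work-up
Reagents that add atoms: tert-butyl hydroperoxide, CC(C)(C)OO
Why: Sharpless asymmetric epoxidation: the allylic alkoxide and the peroxide bind the tartrate-ligated titanium, and L-(+)-tartrate delivers oxygen to the face that gives 2S epoxy alcohols from primary allylic alcohols (the aryl group takes the lowest CIP rank here, so the product is the (S)-2-arylglycidol), while the two electron-poor enoate alkenes carry no directing hydroxyl and are left alone.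

**Step 7**
Reactants: 10 2-[(2S)-2-(hydroxymethyl)oxiran-2-yl]-4-methoxy-5-methylphenyl (Z)-2-methylbut-2-enoate; 11 tiglic acid
Product: 13 [(2R)-2-{5-methoxy-4-methyl-2-[(Z)-2-methylbut-2-enoyloxy]phenyl}oxiran-2-yl]methyl (E)-2-methylbut-2-enoate, via O-tigloyl-N,N'-dicyclohexylisourea 12 (not isolated)
Conditions: DCC, DMAP (5 mol%), CH2Cl2, 0 °C; chromatography on Et3N-washed silica
Reagents that add atoms: none
Why: Steglich esterification of the primary alcohol through the O-acylisourea with tiglic acid, the thermodynamically stable E acid; the oxirane carbon is not touched, and its descriptor changes from S to R only because the acylated CH2O arm now outranks the ring CH2.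

**Compound list**
1 | 4-methoxy-3-methylphenol | Cc1cc(O)ccc1OC | starting material
2 | 2-bromo-4-methoxy-5-methylphenol | Oc1cc(C)c(OC)cc1Br | intermediate
3 | tert-butyldimethyl(prop-2-yn-1-yloxy)silane | C#CCO[Si](C)(C)C(C)(C)C | starting material
4 | tert-butyldimethyl{[2-(4,4,5,5-tetramethyl-1,3,2-dioxaborolan-2-yl)prop-2-en-1-yl]oxy}silane | C=C(CO[Si](C)(C)C(C)(C)C)B1OC(C)(C)C(C)(C)O1 | intermediate
5 | 2-[3-(tert-butyldimethylsilyloxy)prop-1-en-2-yl]-4-methoxy-5-methylphenol | Oc1cc(C)c(OC)cc1C(=C)CO[Si](C)(C)C(C)(C)C | intermediate
6 | (Z)-2-bromobut-2-ene | C/C=C(/C)Br | starting material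
7 | carbon monoxide | [C-]#[O+] | starting material
8 | 2-[3-(tert-butyldimethylsilyloxy)prop-1-en-2-yl]-4-methoxy-5-methylphenyl (Z)-2-methylbut-2-enoate | C/C=C(/C)C(=O)Oc1cc(C)c(OC)cc1C(=C)CO[Si](C)(C)C(C)(C)C | intermediate
9 | 2-(3-hydroxyprop-1-en-2-yl)-4-methoxy-5-methylphenyl (Z)-2-methylbut-2-enoate | C/C=C(/C)C(=O)Oc1cc(C)c(OC)cc1C(=C)CO | intermediate
10 | 2-[(2S)-2-(hydroxymethyl)oxiran-2-yl]-4-methoxy-5-methylphenyl (Z)-2-methylbut-2-enoate | C/C=C(/C)C(=O)Oc1cc(C)c(OC)cc1[C@]1(CO)CO1 | intermediate
11 | tiglic acid ((E)-2-methylbut-2-enoic acid) | OC(=O)/C(C)=C/C | starting material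
12 | O-tigloyl-N,N'-dicyclohexylisourea | C1CCCCC1N=C(NC1CCCCC1)OC(=O)/C(C)=C/C | intermediate
13 | [(2R)-2-{5-methoxy-4-methyl-2-[(Z)-2-methylbut-2-enoyloxy]phenyl}oxiran-2-yl]methyl (E)-2-methylbut-2-enoate | C/C=C(/C)C(=O)Oc1cc(C)c(OC)cc1[C@]1(COC(=O)/C(C)=C/C)CO1 | target

**Step count**
Total steps: 7. Longest linear sequence: 6 (steps 1, 3, 4, 5, 6, 7); step 2 makes the boronate on a side branch.

**Steps most likely to fail**

Step 4. The Z geometry may be lost, by isomerisation of the acylpalladium intermediate or of the aryl ester through a palladium hydride or reversible conjugate addition. The reaction may also stall if the ortho-substituted phenoxide captures the acylpalladium too slowly. The fallback sets out from 5 and returns at 8. Bought angelic acid is converted with 2,4,6-trichlorobenzoyl chloride and Et3N in toluene into the mixed anhydride (Z)-2-methylbut-2-enoic 2,4,6-trichlorobenzoic anhydride F1. F1 is then heated with 5 and Et3N in toluene without a pyridine-type acyl-transfer catalyst (Yamaguchi-type acyl transfer). The hindered aroyl carbonyl directs the phenol to the angeloyl carbon, giving 8.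

Step 6. The angeloyl group may transfer from the phenolic oxygen to the titanium-bound primary alkoxide, the Lewis acidic titanium species may open the benzylic oxirane, or the ortho-substituted aryl group may erode facial selectivity. The fallback sets out from 9 and returns at 13. Alcohol 9 is first esterified with tiglic acid 11 (DCC, DMAP, through 12) to the diester 2-{5-methoxy-4-methyl-2-[(Z)-2-methylbut-2-enoyloxy]phenyl}prop-2-en-1-yl (E)-2-methylbut-2-enoate F2. mCPBA with NaHCO3 in CH2Cl2 at 0 °C should then epoxidise only the electron-rich 1,1-disubstituted aryl alkene, since both enoates are electron-poor, to give the racemic oxirane F3. Preparative chromatography on a chiral stationary phase separates the enantiomers and delivers 13.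

Step 3. Oxidative addition into the electron-rich bromophenoxide may be slow while the α-substituted alkenylboronate protodeboronates, so the coupling stalls. The fallback sets out from 2 and returns at 5.
- The phenol is silylated (TBSCl, imidazole, DMF) to (2-bromo-4-methoxy-5-methylphenoxy)(tert-butyl)dimethylsilane F4.
- Magnesium in THF converts F4 into [2-(tert-butyldimethylsilyloxy)-5-methoxy-4-methylphenyl]magnesium bromide F5.
- F5 is added with catalytic CuI across the triple bond of propargyl alcohol that has first been deprotonated with EtMgBr. The aryl group goes to the internal carbon (alkoxide-directed carbomagnesiation), and protonation gives 2-[2-(tert-butyldimethylsilyloxy)-5-methoxy-4-methylphenyl]prop-2-en-1-ol F6.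
- The primary alcohol is silylated (TBSCl, imidazole) to tert-butyl{2-[3-(tert-butyldimethylsilyloxy)prop-1-en-2-yl]-4-methoxy-5-methylphenoxy}dimethylsilane F7.
- K2CO3 in MeOH at rt cleaves the aryl silyl ether selectively and gives 5.

**Further compounds**
F1 | step 4 | (Z)-2-methylbut-2-enoic 2,4,6-trichlorobenzoic anhydride | C/C=C(/C)C(=O)OC(=O)c1c(Cl)cc(Cl)cc1Cl
F2 | step 6 | 2-{5-methoxy-4-methyl-2-[(Z)-2-methylbut-2-enoyloxy]phenyl}prop-2-en-1-yl (E)-2-methylbut-2-enoate | C/C=C(/C)C(=O)Oc1cc(C)c(OC)cc1C(=C)COC(=O)/C(C)=C/C
F3 | step 6 | racemic (2-{5-methoxy-4-methyl-2-[(Z)-2-methylbut-2-enoyloxy]phenyl}oxiran-2-yl)methyl (E)-2-methylbut-2-enoate | C/C=C(/C)C(=O)Oc1cc(C)c(OC)cc1C1(COC(=O)/C(C)=C/C)CO1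
F4 | step 3 | (2-bromo-4-methoxy-5-methylphenoxy)(tert-butyl)dimethylsilane | CC(C)(C)[Si](C)(C)Oc1cc(C)c(OC)cc1Br
F5 | step 3 | [2-(tert-butyldimethylsilyloxy)-5-methoxy-4-methylphenyl]magnesium bromide | CC(C)(C)[Si](C)(C)Oc1cc(C)c(OC)cc1[Mg]Br
F6 | step 3 | 2-[2-(tert-butyldimethylsilyloxy)-5-methoxy-4-methylphenyl]prop-2-en-1-ol | OCC(=C)c1cc(OC)c(C)cc1O[Si](C)(C)C(C)(C)C
F7 | step 3 | tert-butyl{2-[3-(tert-butyldimethylsilyloxy)prop-1-en-2-yl]-4-methoxy-5-methylphenoxy}dimethylsilane | CC(C)(C)[Si](C)(C)OCC(=C)c1cc(OC)c(C)cc1O[Si](C)(C)C(C)(C)C
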